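(The earlier runs and the new flask are calculated with constants of no real substance; the scatter is artificial.)

**Fraction left.** 28% of the substrate still stood at 0.500 h in the spring run, one of two runs I had, so I reckoned with the fraction left and got a half-life of 0.272 h.

| setting | dusk | spring | birch | ash |
|---|---|---|---|---|
| substrate | 0.050 M | 0.050 M | 0.050 M | 0.050 M |
| first nucleophile | 0.056 M | 0.066 M | 0.0450 M | 0.0580 M |
| second nucleophile | 0.10 M | 0.10 M | 0.100 M | 0.100 M |
| remark | run made earlier | run made earlier |  |  |
| time |  |  | 10 h | 10 h |

| run | time / h | over-reaction product / % | target / % | other capture product / % | solvolysis product / % | substrate / % |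
|---|---|---|---|---|---|---|
| dusk | 1.33 | 11 | 14 | 64 | 4 | 0 |
| dusk | 3.00 | 17 | 7 | 74 | 5 | 2 |
| dusk | 4.00 | 16 | 7 | 70 | 9 | 0 |
| dusk | 6.00 | 20 | 3 | 70 | 4 | 0 |
| dusk | 8.00 | 25 | 6 | 68 | 5 | 0 |
| dusk | 10.0 | 23 | 2 | 68 | 1 | 0 |
| spring | 0.500 | 7 | 16 | 48 | 4 | 28 |
| spring | 1.50 | 11 | 17 | 61 | 4 | 1 |
| spring | 3.00 | 18 | 9 | 69 | 7 | 1 |
| spring | 4.00 | 26 | 6 | 65 | 5 | 0 |
| spring | 6.00 | 25 | 2 | 66 | 8 | 3 |
| spring | 8.00 | 27 | 3 | 68 | 7 | 0 |
| spring | 10.0 | 31 | 0 | 63 | 7 | 0 |

(standard deviation of a reading: 2 percentage points)

- which of these there is most of at the end, counted by the substrate in it, birch (target / over-reaction product / other capture product / solvolysis product)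
- which of these there is most of at the end, counted by the substrate in it, ash (target / over-reaction product / other capture product / solvolysis product)
- final amount of the leader among these, as a percentage of the substrate charged, in birch
- final amount of the leader among these, as a percentage of the substrate charged, in ash

**Time ladder.** On the lowest rung, substrate in the spring run fell to hardly any, a reckoned 0.612%, by 2.00 h. Next came target, which the spring readings showed fading with a half-life of 1.66 h, slower than substrate. Over 10 h, a fraction of 1.54% of any target remained by this reckoning, so I counted target and over-reaction product as one branch.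

**Selectivity factor.** From 6.00 h on, I took other capture product over that branch, multiplied by the charge of first nucleophile over the charge of second. Dusk gave 1.46 and spring 1.48. I carried their mean, 1.47, as the selectivity factor. Solvolysis product read 5.33%. Of the fraction left after solvolysis, other capture product took r parts against one, where r is the factor times the charge of second nucleophile over first. Birch had r = 3.26, which gave 72.5%, and ash had r = 2.53, which gave 67.9%. Both reckoned splits stood above one, so I expected other capture product to lead in birch and in ash.

**The forecast.** It named other capture product at 72% for birch and other capture product at 68% for ash, on a ratio whose fall with first nucleophile it called “consistent with simple competition”. It and I read the same two runs, so our nearness checks nothing.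

**The flasks.** substrate → intermediate (k = 2.50 h⁻¹); first nucleophile + intermediate → target (k = 337 L mol⁻¹ h⁻¹); target → over-reaction product (k = 0.411 h⁻¹); intermediate → solvolysis product (k = 2.45 h⁻¹); second nucleophile + intermediate → other capture product (k = 462 L mol⁻¹ h⁻¹); first nucleophile ⇌ dormant form (K = 0.360, k = 0.573 h⁻¹)

Other capture product led, with 73.0% in birch and 68.7% in ash, and their 10.0 h states returned factors of 1.48 and 1.49. A neighbour of ash, charged with 0.23 M of first nucleophile, has r = 0.639, below one, so the same reckoning gives 36.9% of other capture product. At its end that flask held 39.0% of it, and its leader was over-reaction product, at 57.6%.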